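D, the bis adduct, is asked for as a share of D, L and X taken together, and the book to keep for that share is the one on G.

    E + G → Z + J (k1 = 0.0213 M⁻¹ min⁻¹, Ea1 = 64.0 kJ mol⁻¹)
    G + Z → D + J (k2 = 0.0232 M⁻¹ min⁻¹, Ea2 = 67.0 kJ mol⁻¹)
    G + D → L + J (k3 = 0.0194 M⁻¹ min⁻¹, Ea3 = 56.0 kJ mol⁻¹)
    D ⇌ X (K4 = 11, k4 = 4.16 × 10⁻⁴ min⁻¹, Ea4 = 104 kJ mol⁻¹, ΔH4 = −49.0 kJ mol⁻¹)
    G ⇌ Q (K5 = 0.53, k5 = 1.61 × 10⁻⁴ min⁻¹, Ea5 = 105 kJ mol⁻¹, ΔH5 = −34.0 kJ mol⁻¹)
    (constants at 20 °C)

| flask | E | G | temperature | time | remark |
|---|---|---|---|---|---|
| east | 17 mM | 18.7 mM | −5 °C | 6.0 d |  |
| south-east | 17 mM | 18.7 mM | 20 °C | 6.0 d |  |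
| south-west | 17 mM | 18.7 mM |  | 6.0 d | at −5 °C until 40 h, from then on at 45 °C |
| west | 17 mM | 18.7 mM | 45 °C | 6.0 d |  |

- the constants hold at 20 °C; other temperatures follow from the activation energies and enthalpies

- which flask leads in share of D in all that became D or L or X ("all alike" within 1.5 percentage points) (east / south-east / south-west / west / all alike)
- share of D in all that became D or L or X, east
- share of D in all that became D or L or X, south-east
- share of D in all that became D or L or X, south-west
- share of D in all that became D or L or X, west

1. **Opening balance.** The charge is 18.7 mM of G against 17 mM of E. Reaching D takes two G per E, and 18.7 mM is less than the 34.0 mM that requires, so G is the limiting reagent.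

2. **Entries.** Each G spent leaves one J. It then stands once in Z, twice in D or X, three times in L: 18.7 mM = cG + cQ + cZ + 2(cD + cX) + 3cL. Q is G in another form, made by step 5.

3. **Closing date.** At 20 °C, the lifetime of G against E at its starting amount is 1.92 d, shorter than 6.0 d. Step 2 gains a factor 110 from the coldest to the hottest flask, so this reckoning expects the west book to close inside the time.

4. **The pair.** At 20 °C, D lives 1.67 d against step 4 and 1.91 d against G at its starting amount. Step 4 gains 1500 over the same span and step 3 gains less, 52. So at 45 °C D and X are taken as relaxed. With the equilibrium constant of step 4 at 2.27 in west, the part of cD + cX that is D once relaxed, the pair share 30.6%, is a ceiling on the asked share in west.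

5. **The leak to L.** L grows against the pair at about the ratio k3·cD/(k2·cZ), with cD the pair share of cD + cX. Over the run (cD + cX)/cZ is assumed to rise from nothing to about one, so 0.5 serves as its mean. The 20 °C constants then give a leak of 0.128, and the share of D comes to 27.1%. This figure is rough: those constants stand in for the ones at 45 °C, where k3/k2 is smaller, since Ea2 exceeds Ea3.

6. **Where the hand stops.** This estimate is meant for west, and for south-west once heated. East and south-east stay open, though east, where step 4 runs 1500 times slower than in west, is expected to lead.

The forecast names east as the leader, with 88% in east, 20% in south-east, 27.3% in south-west and 27% in west. Of south-west it says “the hot phase then runs to the same end state”.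

The flasks give 87.7% in east, 19.2% in south-east, 27.0% in south-west and 27.0% in west, so east leads. In south-west, D and X relax at 45 °C with a half-life of 0.674 h, far shorter than 6.0 d. West reads cD/(cD + cX) = 30.6% against the pair share of 30.6%. The forecast stands. The south-west share moves 5 points from its present value once G reaches 33.2 mM, or E falls to 9.29 mM, the other amounts and the time held.

South-west read at 4.0 d has been hot for 2.33 d, which is 83.1 half-lives, so the pair share 30.6% with its leak gives 27.1%. The computed flask gives 27.1%.

Its constants are those of an exercise; the flask was simulated.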